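**Plan**

1. Retrosynthesis (drimane numbering: C3 carbinol carbon, C4 the quaternary C(CH3)(CH2OAc), C5 ring-fusion CH, C10 ring-fusion C-CH3, C9 the CH bearing C11H2-OAr, C8 the =CH2 carbon): cut the aryl ether C11-O, then the acetate, then C4-C5 and C9-C10 together (C8=CH2 drawn back to a methyl), then C1-C2.
2. Enabling feature: the 1,3-dioxygen pair O-C3/C4-CH2-O of ring A is a reduced α-methyl β-keto ester whose α-carbon is C4. C5/C10 and C9/C8 sit where the two E-trisubstituted alkenes of a geranyl chain lie, so an oxidative radical bicyclisation starting at C4 builds rings A and B and the exocyclic alkene in one step.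
3. Forward: geraniol is silylated, hydroxylated at the terminal E-methyl and brominated; the bromide alkylates the dianion of a chiral 2-methylacetoacetate; ring A then ring B close in one step; hydride reduction, primary acetylation, desilylation and Mitsunobu etherification with umbelliferone finish the route.
4. Stereochemistry: C4, C5, C10 and C9 come from the chair-chair transition state of the E,E-diene (axial ester at C4); the absolute sense comes from the (1S,2R,5S)-8-phenylmenthyl ester; C3 comes from axial hydride delivery.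

Key step: step 6

Remark on the chemistry: the antipode of the auxiliary is chosen on the phenyl-shielding model for the planar C4 radical (Z ester, phenyl stacked on the ester face, ring-forming chain syn to the ester carbonyl oxygen); this sense is a model-based assumption, and the two diastereomers of 10 should be separable in any case.

**Step 1**
Reactants: 1 geraniol
Product: 2 tert-butyl{[(2E)-3,7-dimethylocta-2,6-dien-1-yl]oxy}diphenylsilane
Conditions: TBDPSCl (1.1 equiv), imidazole (2.2 equiv), DMF, 0 °C → rt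
Reagents that add atoms: tert-butyl(chloro)diphenylsilane, CC(C)(C)[Si](Cl)(c1ccccc1)c1ccccc1
Why: Silyl ether formation on a primary allylic alcohol, with a silyl group that should survive the allylic oxidation, acetic acid and hydride used later; no stereocentre is formed.

**Step 2**
Reactants: 2 tert-butyl{[(2E)-3,7-dimethylocta-2,6-dien-1-yl]oxy}diphenylsilane
Product: 3 (2E,6E)-8-[(tert-butyldiphenylsilyl)oxy]-2,6-dimethylocta-2,6-dien-1-ol
Conditions: SeO2 (0.1 equiv), t-BuOOH (3 equiv), salicylic acid (0.1 equiv), CH2Cl2, rt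
Reagents that add atoms: tert-butyl hydroperoxide, CC(C)(C)OO (oxygen relayed by selenium dioxide, O=[Se]=O)
Why: Riley allylic oxidation (ene reaction, then [2,3]-sigmatropic shift) should hydroxylate the E-methyl of the more electron-rich terminal alkene and give the (E)-allylic alcohol.

**Step 3**
Reactants: 3 (2E,6E)-8-[(tert-butyldiphenylsilyl)oxy]-2,6-dimethylocta-2,6-dien-1-ol
Product: 4 {[(2E,6E)-8-bromo-3,7-dimethylocta-2,6-dien-1-yl]oxy}(tert-butyl)diphenylsilane
Conditions: CBr4 (1.2 equiv), PPh3 (1.25 equiv), CH2Cl2, 0 °C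
Reagents that add atoms: tetrabromomethane, BrC(Br)(Br)Br
Why: The Appel reaction converts the primary allylic alcohol into the bromide under neutral conditions, without allylic transposition or loss of the silyl ether.

**Step 4**
Reactants: 5 ethyl 2-methyl-3-oxobutanoate; 6 (1S,2R,5S)-5-methyl-2-(2-phenylpropan-2-yl)cyclohexan-1-ol [(+)-8-phenylmenthol]
Product: 7 (1S,2R,5S)-5-methyl-2-(2-phenylpropan-2-yl)cyclohexyl 2-methyl-3-oxobutanoate (C2 epimers)
Conditions: DMAP (0.2 equiv), toluene, reflux, EtOH distilled off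
Reagents that add atoms: none
Why: DMAP-catalysed transesterification of a β-keto ester (through the acylketene) installs the chiral ester; the C2 stereocentre is of no consequence because it later becomes the radical carbon.

**Step 5**
Reactants: 7 (1S,2R,5S)-5-methyl-2-(2-phenylpropan-2-yl)cyclohexyl 2-methyl-3-oxobutanoate; 4 {[(2E,6E)-8-bromo-3,7-dimethylocta-2,6-dien-1-yl]oxy}(tert-butyl)diphenylsilane
Product: 9 (1S,2R,5S)-5-methyl-2-(2-phenylpropan-2-yl)cyclohexyl (6E,10E)-12-[(tert-butyldiphenylsilyl)oxy]-2,6,10-trimethyl-3-oxododeca-6,10-dienoate (C2 epimers), via sodium lithium dienolate 8 (not isolated)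
Conditions: NaH (1.1 equiv), THF, 0 °C; n-BuLi (1.05 equiv), 0 °C; then 4, 0 °C; sat. aq. NH4Cl
Reagents that add atoms: none
Why: γ-Alkylation of a β-keto ester dianion with an allylic bromide forms the C1-C2 bond at the more reactive terminal carbanion and leaves both E-alkenes untouched.

**Step 6**
Reactants: 9 (1S,2R,5S)-5-methyl-2-(2-phenylpropan-2-yl)cyclohexyl (6E,10E)-12-[(tert-butyldiphenylsilyl)oxy]-2,6,10-trimethyl-3-oxododeca-6,10-dienoate
Product: 10 (1S,2R,5S)-5-methyl-2-(2-phenylpropan-2-yl)cyclohexyl (1S,4aR,5R,8aS)-5-{[(tert-butyldiphenylsilyl)oxy]methyl}-1,4a-dimethyl-6-methylidene-2-oxodecahydronaphthalene-1-carboxylate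
Conditions: Mn(OAc)3·2H2O (2.2 equiv), Cu(OAc)2·H2O (1.0 equiv, turned over by the manganese oxidant), degassed AcOH (0.02 M), rt → 50 °C; minor diastereomer removed by chromatography
Reagents that add atoms: none
Why: Mn(OAc)3 oxidises the enol of the α-methyl β-keto ester to the electrophilic tertiary C4 radical, which adds to C5 of the 6,7-alkene (C4-C5 bond, ring A, 6-endo-trig), the tertiary C10 radical so formed adds to C9 of the 10,11-alkene (ring B, 6-endo-trig), and Cu(OAc)2 captures the tertiary C8 radical as an organocopper species that loses a hydrogen of the adjacent methyl group to leave the exocyclic C8=CH2. The closest known reaction type is the oxidative free-radical polycyclisation of unsaturated α-alkyl β-keto esters with trivalent manganese and divalent copper, which is documented for trans-decalins carrying an axial ester on a quaternary carbon and an exocyclic methylene at the terminus. Both closures are 6-endo and not 5-exo because each trisubstituted alkene is attacked at its CH carbon so that a tertiary radical results. Relative configuration follows from a chair-chair transition state of the E,E-diene: trans ring fusion at C5/C10, equatorial CH2OSi at C9, and at C4 an axial ester cis to the C10 methyl, because in the planar radical the methyl group lies syn to the ketone oxygen and the ester syn to C2 (allylic strain) and the new bond forms perpendicular to that plane. Absolute configuration comes from the auxiliary, whose phenyl ring stacks over one face of the ester-conjugated radical so that C5 should add to the open face and give the (1S,4aR,5R,8aS) decalin. The step needs 6-endo regiochemistry, cyclisation of the C10 radical before its oxidation and exo- over endo-alkene formation, which the alkene substitution pattern, a dilute solution and the preference of the copper-mediated elimination for the unhindered methyl hydrogens should secure.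

**Step 7**
Reactants: 10 (1S,2R,5S)-5-methyl-2-(2-phenylpropan-2-yl)cyclohexyl (1S,4aR,5R,8aS)-5-{[(tert-butyldiphenylsilyl)oxy]methyl}-1,4a-dimethyl-6-methylidene-2-oxodecahydronaphthalene-1-carboxylate
Product: 11 [(1R,2R,4aR,5R,8aS)-5-{[(tert-butyldiphenylsilyl)oxy]methyl}-2-hydroxy-1,4a-dimethyl-6-methylidenedecahydronaphthalen-1-yl]methanol
Conditions: LiAlH4 (3 equiv), THF, 0 °C → rt; then H2O
Reagents that add atoms: none
Why: Hydride reduction in which axial attack on the C3 ketone, on the face away from the axial C4 ester, should give the equatorial (R)-carbinol, after which the neighbouring alkoxyaluminium hydride should deliver hydride to the hindered ester and release the auxiliary.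

**Step 8**
Reactants: 11 [(1R,2R,4aR,5R,8aS)-5-{[(tert-butyldiphenylsilyl)oxy]methyl}-2-hydroxy-1,4a-dimethyl-6-methylidenedecahydronaphthalen-1-yl]methanol
Product: 12 [(1R,2R,4aR,5R,8aS)-5-{[(tert-butyldiphenylsilyl)oxy]methyl}-2-hydroxy-1,4a-dimethyl-6-methylidenedecahydronaphthalen-1-yl]methyl acetate
Conditions: AcCl (1.05 equiv), 2,4,6-collidine (2 equiv), CH2Cl2, −78 °C
Reagents that add atoms: acetyl chloride, CC(=O)Cl
Why: Kinetically controlled acylation should take the primary hydroxyl in preference to the secondary one, which is flanked by the quaternary C4; no stereocentre is touched.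

**Step 9**
Reactants: 12 [(1R,2R,4aR,5R,8aS)-5-{[(tert-butyldiphenylsilyl)oxy]methyl}-2-hydroxy-1,4a-dimethyl-6-methylidenedecahydronaphthalen-1-yl]methyl acetate
Product: 13 [(1R,2R,4aR,5R,8aS)-2-hydroxy-5-(hydroxymethyl)-1,4a-dimethyl-6-methylidenedecahydronaphthalen-1-yl]methyl acetate
Conditions: TBAF (2 equiv), AcOH (2 equiv), THF, rt
Reagents that add atoms: none
Why: Fluoride-mediated desilylation, buffered with acetic acid so that the acetate should neither be cleaved nor migrate to the neighbouring C3 hydroxyl.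

**Step 10**
Reactants: 13 [(1R,2R,4aR,5R,8aS)-2-hydroxy-5-(hydroxymethyl)-1,4a-dimethyl-6-methylidenedecahydronaphthalen-1-yl]methyl acetate; 14 7-hydroxy-2H-chromen-2-one (umbelliferone)
Product: 15 [(1R,2R,4aR,5R,8aS)-2-hydroxy-1,4a-dimethyl-6-methylidene-5-{[(2-oxo-2H-chromen-7-yl)oxy]methyl}decahydronaphthalen-1-yl]methyl acetate (CNP0271943.1)
Conditions: PPh3 (1.5 equiv), DIAD (1.5 equiv), THF, 0 °C → rt
Reagents that add atoms: none
Why: Mitsunobu etherification, in which the acidic phenol should displace the activated primary C11 oxygen while the hindered secondary C3 hydroxyl stays unreacted; no stereocentre is involved.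

**Compound list**

1 | geraniol, (2E)-3,7-dimethylocta-2,6-dien-1-ol | CC(C)=CCC/C(C)=C/CO | starting material
2 | tert-butyl{[(2E)-3,7-dimethylocta-2,6-dien-1-yl]oxy}diphenylsilane | CC(C)=CCC/C(C)=C/CO[Si](c1ccccc1)(c1ccccc1)C(C)(C)C | intermediate
3 | (2E,6E)-8-[(tert-butyldiphenylsilyl)oxy]-2,6-dimethylocta-2,6-dien-1-ol | OC/C(C)=C/CC/C(C)=C/CO[Si](c1ccccc1)(c1ccccc1)C(C)(C)C | intermediate
4 | {[(2E,6E)-8-bromo-3,7-dimethylocta-2,6-dien-1-yl]oxy}(tert-butyl)diphenylsilane | BrC/C(C)=C/CC/C(C)=C/CO[Si](c1ccccc1)(c1ccccc1)C(C)(C)C | intermediate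
5 | ethyl 2-methyl-3-oxobutanoate (racemic) | CCOC(=O)C(C)C(C)=O | starting material
6 | (1S,2R,5S)-5-methyl-2-(2-phenylpropan-2-yl)cyclohexan-1-ol, (+)-8-phenylmenthol | CC(C)(c1ccccc1)[C@H]1CC[C@H](C)C[C@@H]1O | starting material
7 | (1S,2R,5S)-5-methyl-2-(2-phenylpropan-2-yl)cyclohexyl 2-methyl-3-oxobutanoate (C2 epimers) | CC(C)(c1ccccc1)[C@H]1CC[C@H](C)C[C@@H]1OC(=O)C(C)C(C)=O | intermediate
8 | sodium lithium dienolate (dianion) of 7 | CC(C)(c1ccccc1)[C@H]1CC[C@H](C)C[C@@H]1OC(=O)[C-](C)C(=O)[CH2-].[Na+].[Li+] | intermediate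
9 | (1S,2R,5S)-5-methyl-2-(2-phenylpropan-2-yl)cyclohexyl (6E,10E)-12-[(tert-butyldiphenylsilyl)oxy]-2,6,10-trimethyl-3-oxododeca-6,10-dienoate (C2 epimers) | CC(C)(c1ccccc1)[C@H]1CC[C@H](C)C[C@@H]1OC(=O)C(C)C(=O)CC/C(C)=C/CC/C(C)=C/CO[Si](c1ccccc1)(c1ccccc1)C(C)(C)C | intermediate
10 | (1S,2R,5S)-5-methyl-2-(2-phenylpropan-2-yl)cyclohexyl (1S,4aR,5R,8aS)-5-{[(tert-butyldiphenylsilyl)oxy]methyl}-1,4a-dimethyl-6-methylidene-2-oxodecahydronaphthalene-1-carboxylate | C=C1CC[C@@H]2[C@](C)(C(=O)O[C@H]3C[C@@H](C)CC[C@@H]3C(C)(C)c3ccccc3)C(=O)CC[C@@]2(C)[C@@H]1CO[Si](c1ccccc1)(c1ccccc1)C(C)(C)C | intermediate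
11 | [(1R,2R,4aR,5R,8aS)-5-{[(tert-butyldiphenylsilyl)oxy]methyl}-2-hydroxy-1,4a-dimethyl-6-methylidenedecahydronaphthalen-1-yl]methanol | C=C1CC[C@@H]2[C@](C)(CO)[C@H](O)CC[C@@]2(C)[C@@H]1CO[Si](c1ccccc1)(c1ccccc1)C(C)(C)C | intermediate
12 | [(1R,2R,4aR,5R,8aS)-5-{[(tert-butyldiphenylsilyl)oxy]methyl}-2-hydroxy-1,4a-dimethyl-6-methylidenedecahydronaphthalen-1-yl]methyl acetate | C=C1CC[C@@H]2[C@](C)(COC(C)=O)[C@H](O)CC[C@@]2(C)[C@@H]1CO[Si](c1ccccc1)(c1ccccc1)C(C)(C)C | intermediate
13 | [(1R,2R,4aR,5R,8aS)-2-hydroxy-5-(hydroxymethyl)-1,4a-dimethyl-6-methylidenedecahydronaphthalen-1-yl]methyl acetate | C=C1CC[C@@H]2[C@](C)(COC(C)=O)[C@H](O)CC[C@@]2(C)[C@@H]1CO | intermediate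
14 | 7-hydroxy-2H-chromen-2-one (umbelliferone) | Oc1ccc2ccc(=O)oc2c1 | starting material
15 | [(1R,2R,4aR,5R,8aS)-2-hydroxy-1,4a-dimethyl-6-methylidene-5-{[(2-oxo-2H-chromen-7-yl)oxy]methyl}decahydronaphthalen-1-yl]methyl acetate | C=C1CC[C@@H]2[C@](C)(COC(C)=O)[C@H](O)CC[C@@]2(C)[C@@H]1COc1ccc2ccc(=O)oc2c1 | target

**Step count and risks**

Total steps: 10. Longest linear sequence: 9 (steps 1-3 and 5-10; step 4 is a side branch).

Steps most likely to fail:

Step 6. The auxiliary may shield the radical face poorly or in the opposite sense, the C10 radical may be oxidised before ring B closes, or some endocyclic alkene may form. Fallback, setting out from 4 and 5: the dianion of 5 (NaH, n-BuLi, THF, 0 °C) is alkylated with 4 to give ethyl (6E,10E)-12-[(tert-butyldiphenylsilyl)oxy]-2,6,10-trimethyl-3-oxododeca-6,10-dienoate F1. The same Mn(OAc)3/Cu(OAc)2 cyclisation in AcOH should give the racemic ethyl 5-{[(tert-butyldiphenylsilyl)oxy]methyl}-1,4a-dimethyl-6-methylidene-2-oxodecahydronaphthalene-1-carboxylate F2, and LiAlH4 should give the racemic diol F3. Kinetic resolution by lipase-catalysed acetylation of the primary hydroxyl (immobilised Candida antarctica lipase B, vinyl acetate, t-BuOMe) then replaces auxiliary control and installs the acetate at the same time, so the fallback comes back to the route at 12 (or at 11, as the unreacted diol, if the enzyme acylates the antipode faster).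

Step 8. Acetylation may not discriminate enough between the neopentyl primary and the secondary hydroxyl, or the acetyl group may migrate between them. Fallback, setting out from 10: NaBH4 (MeOH, 0 °C) should reduce only the ketone and give the (1S,2R,5S)-8-phenylmenthyl (1S,2R,4aR,5R,8aS)-2-hydroxy ester F4. TESOTf/2,6-lutidine gives its 2-O-triethylsilyl ether F5, LiAlH4 gives the primary alcohol [(1R,2R,4aR,5R,8aS)-5-{[(tert-butyldiphenylsilyl)oxy]methyl}-1,4a-dimethyl-6-methylidene-2-[(triethylsilyl)oxy]decahydronaphthalen-1-yl]methanol F6, whose only free hydroxyl is acetylated (Ac2O, DMAP, pyridine) to the acetate F7. HF·pyridine in THF then removes both silyl groups, and the fallback comes back to the route at 13.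

Step 10. Displacement at the β-branched primary C11 may be slow, and the activated oxygen may instead be eliminated towards the conjugated diene. Fallback, setting out from 13: the aryl-oxygen bond is formed instead of the alkyl-oxygen bond, by C-O cross-coupling of 13 with 7-bromo-2H-chromen-2-one under zerovalent palladium catalysis (Pd2(dba)3, tBuBrettPhos, Cs2CO3, toluene, 80 °C). The hindered secondary hydroxyl should not compete, and the fallback comes back to the route directly at 15.

**Further compounds**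

F1 | step 6 | ethyl (6E,10E)-12-[(tert-butyldiphenylsilyl)oxy]-2,6,10-trimethyl-3-oxododeca-6,10-dienoate | CCOC(=O)C(C)C(=O)CC/C(C)=C/CC/C(C)=C/CO[Si](c1ccccc1)(c1ccccc1)C(C)(C)C
F2 | step 6 | racemic ethyl (1S*,4aR*,5R*,8aS*)-5-{[(tert-butyldiphenylsilyl)oxy]methyl}-1,4a-dimethyl-6-methylidene-2-oxodecahydronaphthalene-1-carboxylate (both enantiomers) | C=C1CC[C@@H]2[C@](C)(C(=O)OCC)C(=O)CC[C@@]2(C)[C@@H]1CO[Si](c1ccccc1)(c1ccccc1)C(C)(C)C.C=C1CC[C@H]2[C@@](C)(C(=O)OCC)C(=O)CC[C@]2(C)[C@H]1CO[Si](c1ccccc1)(c1ccccc1)C(C)(C)C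
F3 | step 6 | racemic [(1R*,2R*,4aR*,5R*,8aS*)-5-{[(tert-butyldiphenylsilyl)oxy]methyl}-2-hydroxy-1,4a-dimethyl-6-methylidenedecahydronaphthalen-1-yl]methanol (both enantiomers) | C=C1CC[C@@H]2[C@](C)(CO)[C@H](O)CC[C@@]2(C)[C@@H]1CO[Si](c1ccccc1)(c1ccccc1)C(C)(C)C.C=C1CC[C@H]2[C@@](C)(CO)[C@@H](O)CC[C@]2(C)[C@H]1CO[Si](c1ccccc1)(c1ccccc1)C(C)(C)C
F4 | step 8 | (1S,2R,5S)-5-methyl-2-(2-phenylpropan-2-yl)cyclohexyl (1S,2R,4aR,5R,8aS)-5-{[(tert-butyldiphenylsilyl)oxy]methyl}-2-hydroxy-1,4a-dimethyl-6-methylidenedecahydronaphthalene-1-carboxylate | C=C1CC[C@@H]2[C@](C)(C(=O)O[C@H]3C[C@@H](C)CC[C@@H]3C(C)(C)c3ccccc3)[C@H](O)CC[C@@]2(C)[C@@H]1CO[Si](c1ccccc1)(c1ccccc1)C(C)(C)C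
F5 | step 8 | (1S,2R,5S)-5-methyl-2-(2-phenylpropan-2-yl)cyclohexyl (1S,2R,4aR,5R,8aS)-5-{[(tert-butyldiphenylsilyl)oxy]methyl}-1,4a-dimethyl-6-methylidene-2-[(triethylsilyl)oxy]decahydronaphthalene-1-carboxylate | C=C1CC[C@@H]2[C@](C)(C(=O)O[C@H]3C[C@@H](C)CC[C@@H]3C(C)(C)c3ccccc3)[C@H](O[Si](CC)(CC)CC)CC[C@@]2(C)[C@@H]1CO[Si](c1ccccc1)(c1ccccc1)C(C)(C)C
F6 | step 8 | [(1R,2R,4aR,5R,8aS)-5-{[(tert-butyldiphenylsilyl)oxy]methyl}-1,4a-dimethyl-6-methylidene-2-[(triethylsilyl)oxy]decahydronaphthalen-1-yl]methanol | C=C1CC[C@@H]2[C@](C)(CO)[C@H](O[Si](CC)(CC)CC)CC[C@@]2(C)[C@@H]1CO[Si](c1ccccc1)(c1ccccc1)C(C)(C)C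
F7 | step 8 | [(1R,2R,4aR,5R,8aS)-5-{[(tert-butyldiphenylsilyl)oxy]methyl}-1,4a-dimethyl-6-methylidene-2-[(triethylsilyl)oxy]decahydronaphthalen-1-yl]methyl acetate | C=C1CC[C@@H]2[C@](C)(COC(C)=O)[C@H](O[Si](CC)(CC)CC)CC[C@@]2(C)[C@@H]1CO[Si](c1ccccc1)(c1ccccc1)C(C)(C)C
F0 | step 10 | none | none
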